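**Plan**

Numbering (azulene): C1(=CH2), C2(OH), C3, C3a, C4(=CH2), C5(OH), C6, C7, C8(OH), C8a; the side chain on C7 is C1'–C7', attached through C2', with the acetate on C3'.
Cuts: (a) C8–C8a. C1(=CH2)–C8a–C8(OH) is a homoallylic alcohol in which the exocyclic alkene of the five-membered ring and the carbinol of the seven-membered ring meet at the ring-fusion carbon, the retron of a carbonyl allylation with allylic transposition. (b) C4–C5, an alkenyllithium plus a δ-lactone whose ring oxygen is O-C3'. (c) C7–C8, a formyl anion equivalent added to the unsaturated lactone. (d) The lactone itself, by syn-aldol and Z-olefination.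
Forward: the five-membered ring comes from (S)-4-silyloxycyclopentenone and is elaborated (alkynyl, hydroxymethyl, alkenyl iodide). The lactone carrying C5–C8 and the side chain is made separately. The two are joined at C4–C5, which frees only O-C3' for acetylation. The seven-membered ring is closed last by an intramolecular Nozaki–Hiyama–Kishi allylation, followed by desilylation.
Stereochemistry: C2'/C3' from an auxiliary-controlled syn-aldol; C7 from conjugate addition trans to the neighbouring methyl-bearing carbon of the lactone; C3a from anti conjugate addition to the silyloxy enone; C2 from a cis-selective Luche reduction; C5 from a CBS reduction; C8 and C8a from the chair transition state of the ring closure.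

Key step: step 19

Remark: compounds 3 and 11 are assumed to be purchasable as the enantiomers shown (both antipodes of each are catalogue items).

**Route**

Step 1
Reactants: 1 4-methylpent-3-en-1-ol
Product: 2 4-methylpent-3-enal
Conditions: PhI(OAc)2, 2,2,6,6-tetramethylpiperidin-1-oxyl (TEMPO, 10 mol %), CH2Cl2, rt; used as a solution
Reagents that add atoms: none
Why: TEMPO-catalysed oxidation with PhI(OAc)2 stops at the aldehyde under non-basic conditions, so the β,γ-alkene should not move into conjugation.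

Step 2
Reactants: 3 (R)-4-benzyl-3-propanoyl-1,3-thiazolidine-2-thione; 2 4-methylpent-3-enal
Product: 5 (R)-4-benzyl-3-[(2R,3S)-3-hydroxy-2,6-dimethylhept-5-enoyl]-1,3-thiazolidine-2-thione, via titanium enolate 4 (not isolated)
Conditions: 3, TiCl4, i-Pr2NEt, N-methyl-2-pyrrolidinone, CH2Cl2, 0 °C; then 2, −78 → 0 °C; aq. NH4Cl
Reagents that add atoms: titanium tetrachloride, Cl[Ti](Cl)(Cl)Cl (into 4 only)
Why: Titanium-mediated thiazolidinethione aldol in the Evans-syn mode: the Z-enolate reacts through a non-chelated chair with the aldehyde anti to the benzyl group, which should set the 2R,3S syn pair (the future C2' and C3').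

Step 3
Reactants: 5 (R)-4-benzyl-3-[(2R,3S)-3-hydroxy-2,6-dimethylhept-5-enoyl]-1,3-thiazolidine-2-thione
Product: 6 (R)-4-benzyl-3-[(2R,3S)-2,6-dimethyl-3-(triethylsilyloxy)hept-5-enoyl]-1,3-thiazolidine-2-thione
Conditions: Et3SiOTf, 2,6-lutidine, CH2Cl2, −78 °C
Reagents that add atoms: triethylsilyl trifluoromethanesulfonate, CC[Si](CC)(CC)OS(=O)(=O)C(F)(F)F
Why: Silylation of the secondary alcohol blocks retro-aldol and elimination in the following reduction and olefination.

Step 4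
Reactants: 6 (R)-4-benzyl-3-[(2R,3S)-2,6-dimethyl-3-(triethylsilyloxy)hept-5-enoyl]-1,3-thiazolidine-2-thione
Product: 7 (2R,3S)-2,6-dimethyl-3-(triethylsilyloxy)hept-5-enal
Conditions: i-Bu2AlH, CH2Cl2, −78 °C; aq. potassium sodium tartrate
Reagents that add atoms: none
Why: Reductive cleavage of the auxiliary: the thiazolidinethione imide is reduced directly to the aldehyde through a stable aluminium hemiaminal, at a temperature where the α-centre should not epimerise.

Step 5
Reactants: 7 (2R,3S)-2,6-dimethyl-3-(triethylsilyloxy)hept-5-enal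
Product: 9 (5S,6S)-5-methyl-6-(3-methylbut-2-en-1-yl)-5,6-dihydro-2H-pyran-2-one, via Z-enoate 8 (not isolated)
Conditions: (CF3CH2O)2P(O)CH2CO2Me, KN(SiMe3)2, 18-crown-6, THF, −78 °C; then p-TsOH·H2O (cat.), MeOH, rt
Reagents that add atoms: methyl bis(2,2,2-trifluoroethyl)phosphonoacetate, COC(=O)CP(=O)(OCC(F)(F)F)OCC(F)(F)F
Why: Still–Gennari Z-selective Horner–Wadsworth–Emmons olefination, then acid-mediated desilylation and lactonization; only the Z ester can close, so any E isomer is left behind.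

Step 6
Reactants: 9 (5S,6S)-5-methyl-6-(3-methylbut-2-en-1-yl)-5,6-dihydro-2H-pyran-2-one
Product: 10 (4R,5S,6S)-4-(1,3-dithian-2-yl)-5-methyl-6-(3-methylbut-2-en-1-yl)oxan-2-one
Conditions: 1,3-dithiane, n-BuLi, THF, −30 °C; HMPA, −78 °C; then 9; AcOH quench
Reagents that add atoms: 2-lithio-1,3-dithiane (from 1,3-dithiane and n-BuLi), [Li]C1SCCCS1
Why: Michael addition of the sulfur-stabilised carbanion (a formyl anion equivalent), steered to 1,4 by HMPA, should occur axially on the half-chair anti to the adjacent C5 methyl group and set C4 of the lactone (the future C7) trans to it.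

Step 7
Reactants: 11 (S)-4-(tert-butyldimethylsilyloxy)cyclopent-2-en-1-one
Product: 13 (S)-4-[(trimethylsilyl)ethynyl]cyclopent-2-en-1-one, via silyloxy ketone 12 (not isolated)
Conditions: Me2AlC≡CSiMe3 (from LiC≡CSiMe3 and Me2AlCl), Ni(acac)2 (5 mol %), i-Bu2AlH (5 mol %, gives zerovalent nickel), Et2O, −5 °C; aq. work-up; then 1,8-diazabicyclo[5.4.0]undec-7-ene (DBU), CH2Cl2, 0 °C, short contact
Reagents that add atoms: dimethyl[(trimethylsilyl)ethynyl]aluminium, C[Al](C)C#C[Si](C)(C)C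
Why: Nickel-catalysed conjugate alkynylation with an alkynylalane adds anti to the C4 silyloxy group, and E1cB loss of silanolate then transposes the enone so that the new centre (the future C3a) becomes C4 of a cyclopentenone.

Step 8
Reactants: 13 (S)-4-[(trimethylsilyl)ethynyl]cyclopent-2-en-1-one
Product: 14 (S)-2-(hydroxymethyl)-4-[(trimethylsilyl)ethynyl]cyclopent-2-en-1-one
Conditions: aq. HCHO, imidazole, THF/H2O, rt
Reagents that add atoms: formaldehyde, C=O
Why: Morita–Baylis–Hillman α-hydroxymethylation of the cyclic enone creates no stereocentre, and the weak aqueous amine base should leave the γ-centre untouched.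

Step 9
Reactants: 14 (S)-2-(hydroxymethyl)-4-[(trimethylsilyl)ethynyl]cyclopent-2-en-1-one
Product: 16 (1R,4S)-4-ethynyl-2-(hydroxymethyl)cyclopent-2-en-1-ol, via silylalkyne diol 15 (not isolated)
Conditions: NaBH4, CeCl3·7H2O, MeOH, −78 °C; then K2CO3, MeOH, rt
Reagents that add atoms: none
Why: Luche 1,2-reduction delivers hydride anti to the C4 substituent to give the cis-1,4 alcohol (the future C2), and methanolic K2CO3 then cleaves the alkynyl C–Si bond.

Step 10
Reactants: 16 (1R,4S)-4-ethynyl-2-(hydroxymethyl)cyclopent-2-en-1-ol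
Product: 17 (1R,4S)-1-(tert-butyldimethylsilyloxy)-2-[(tert-butyldimethylsilyloxy)methyl]-4-ethynylcyclopent-2-ene
Conditions: t-BuMe2SiCl, imidazole, DMF, rt
Reagents that add atoms: tert-butyldimethylsilyl chloride, CC(C)(C)[Si](C)(C)Cl
Why: Standard silylation of both hydroxyls gives ethers that tolerate the organometallic steps and can later be told apart as primary and secondary.

Step 11
Reactants: 17 (1R,4S)-1-(tert-butyldimethylsilyloxy)-2-[(tert-butyldimethylsilyloxy)methyl]-4-ethynylcyclopent-2-ene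
Product: 19 (1R,4S)-1-(tert-butyldimethylsilyloxy)-2-[(tert-butyldimethylsilyloxy)methyl]-4-(1-iodoethenyl)cyclopent-2-ene, via alkenylalane 18 (not isolated)
Conditions: NiCl2(dppp) (3 mol %; dppp = 1,3-bis(diphenylphosphino)propane), i-Bu2AlH, THF, 0 °C → rt; then N-iodosuccinimide, −78 → 0 °C
Reagents that add atoms: diisobutylaluminium hydride, CC(C)C[AlH]CC(C)C (into 18 only); N-iodosuccinimide, O=C1CCC(=O)N1I
Why: Nickel-catalysed α-selective hydroalumination of the terminal alkyne places aluminium on the internal carbon, and iodinolysis of the C–Al bond gives the 1,1-disubstituted alkenyl iodide.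

Step 12
Reactants: 19 (1R,4S)-1-(tert-butyldimethylsilyloxy)-2-[(tert-butyldimethylsilyloxy)methyl]-4-(1-iodoethenyl)cyclopent-2-ene; 10 (4R,5S,6S)-4-(1,3-dithian-2-yl)-5-methyl-6-(3-methylbut-2-en-1-yl)oxan-2-one
Product: 21 (5R,6S,7S)-2-[(1S,4R)-4-(tert-butyldimethylsilyloxy)-3-[(tert-butyldimethylsilyloxy)methyl]cyclopent-2-en-1-yl]-5-(1,3-dithian-2-yl)-7-hydroxy-6,10-dimethylundeca-1,9-dien-3-one, via alkenyllithium 20 (not isolated)
Conditions: 19, t-BuLi (2 equiv), Et2O, −78 °C; then 10 in THF, −78 °C; AcOH quench at −78 °C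
Reagents that add atoms: tert-butyllithium, [Li]C(C)(C)C (lithium into 20 only)
Why: Iodine–lithium exchange followed by acyl substitution at the lactone carbonyl; the tetrahedral lithium hemiketal should persist at −78 °C, so one alkenyl group adds and the ring oxygen is released as the only free hydroxyl (O-C3').

Step 13
Reactants: 21 (5R,6S,7S)-2-[(1S,4R)-4-(tert-butyldimethylsilyloxy)-3-[(tert-butyldimethylsilyloxy)methyl]cyclopent-2-en-1-yl]-5-(1,3-dithian-2-yl)-7-hydroxy-6,10-dimethylundeca-1,9-dien-3-one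
Product: 22 (5R,6S,7S)-7-acetoxy-2-[(1S,4R)-4-(tert-butyldimethylsilyloxy)-3-[(tert-butyldimethylsilyloxy)methyl]cyclopent-2-en-1-yl]-5-(1,3-dithian-2-yl)-6,10-dimethylundeca-1,9-dien-3-one
Conditions: Ac2O, pyridine, 4-(dimethylamino)pyridine (cat.), CH2Cl2, 0 °C → rt
Reagents that add atoms: acetic anhydride, CC(=O)OC(C)=O
Why: Acylation of the single free secondary hydroxyl installs the acetate of the target and traps the open-chain hydroxy ketone form.

Step 14
Reactants: 22 (5R,6S,7S)-7-acetoxy-2-[(1S,4R)-4-(tert-butyldimethylsilyloxy)-3-[(tert-butyldimethylsilyloxy)methyl]cyclopent-2-en-1-yl]-5-(1,3-dithian-2-yl)-6,10-dimethylundeca-1,9-dien-3-one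
Product: 23 (3S,5R,6S,7S)-7-acetoxy-2-[(1S,4R)-4-(tert-butyldimethylsilyloxy)-3-[(tert-butyldimethylsilyloxy)methyl]cyclopent-2-en-1-yl]-5-(1,3-dithian-2-yl)-6,10-dimethylundeca-1,9-dien-3-ol
Conditions: (R)-2-methyl-CBS-oxazaborolidine [(R)-1-methyl-3,3-diphenyltetrahydro-1H,3H-pyrrolo[1,2-c][1,3,2]oxazaborole, 0.5 equiv], catecholborane, toluene, −78 °C
Reagents that add atoms: none
Why: Corey–Bakshi–Shibata reduction: the α-branched alkenyl group acts as the large substituent, so the (R)-catalyst should deliver hydride to give the (S)-carbinol (the future C5) under reagent control, with the acetate untouched.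

Step 15
Reactants: 23 (3S,5R,6S,7S)-7-acetoxy-2-[(1S,4R)-4-(tert-butyldimethylsilyloxy)-3-[(tert-butyldimethylsilyloxy)methyl]cyclopent-2-en-1-yl]-5-(1,3-dithian-2-yl)-6,10-dimethylundeca-1,9-dien-3-ol
Product: 24 (3S,5R,6S,7S)-7-acetoxy-3-(tert-butyldimethylsilyloxy)-2-[(1S,4R)-4-(tert-butyldimethylsilyloxy)-3-[(tert-butyldimethylsilyloxy)methyl]cyclopent-2-en-1-yl]-5-(1,3-dithian-2-yl)-6,10-dimethylundeca-1,9-diene
Conditions: t-BuMe2SiOTf, 2,6-lutidine, CH2Cl2, −78 → 0 °C
Reagents that add atoms: tert-butyldimethylsilyl trifluoromethanesulfonate, CC(C)(C)[Si](C)(C)OS(=O)(=O)C(F)(F)F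
Why: Silylation of the hindered allylic alcohol prevents lactol formation with the later aldehyde and keeps the aldehyde acyclic for the ring closure.

Step 16
Reactants: 24 (3S,5R,6S,7S)-7-acetoxy-3-(tert-butyldimethylsilyloxy)-2-[(1S,4R)-4-(tert-butyldimethylsilyloxy)-3-[(tert-butyldimethylsilyloxy)methyl]cyclopent-2-en-1-yl]-5-(1,3-dithian-2-yl)-6,10-dimethylundeca-1,9-diene
Product: 25 (3S,5R,6S,7S)-7-acetoxy-3-(tert-butyldimethylsilyloxy)-2-[(1S,4R)-4-(tert-butyldimethylsilyloxy)-3-(hydroxymethyl)cyclopent-2-en-1-yl]-5-(1,3-dithian-2-yl)-6,10-dimethylundeca-1,9-diene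
Conditions: HF·pyridine, pyridine, THF, 0 °C
Reagents that add atoms: none
Why: Buffered HF·pyridine should cleave the unhindered primary silyl ether much faster than the two secondary ones.

Step 17
Reactants: 25 (3S,5R,6S,7S)-7-acetoxy-3-(tert-butyldimethylsilyloxy)-2-[(1S,4R)-4-(tert-butyldimethylsilyloxy)-3-(hydroxymethyl)cyclopent-2-en-1-yl]-5-(1,3-dithian-2-yl)-6,10-dimethylundeca-1,9-diene
Product: 27 (3S,5R,6S,7S)-7-acetoxy-2-[(1S,4R)-3-(bromomethyl)-4-(tert-butyldimethylsilyloxy)cyclopent-2-en-1-yl]-3-(tert-butyldimethylsilyloxy)-5-(1,3-dithian-2-yl)-6,10-dimethylundeca-1,9-diene, via allylic mesylate 26 (not isolated)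
Conditions: MsCl, Et3N, CH2Cl2, −20 °C; then LiBr, THF, 0 °C
Reagents that add atoms: methanesulfonyl chloride, CS(=O)(=O)Cl (into 26 only); lithium bromide, [Li+].[Br-]
Why: Mesylation and SN2 displacement by bromide (Finkelstein-type) give the allylic bromide; an SN2' isomer would lead to the same allylchromium reagent.

Step 18
Reactants: 27 (3S,5R,6S,7S)-7-acetoxy-2-[(1S,4R)-3-(bromomethyl)-4-(tert-butyldimethylsilyloxy)cyclopent-2-en-1-yl]-3-(tert-butyldimethylsilyloxy)-5-(1,3-dithian-2-yl)-6,10-dimethylundeca-1,9-diene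
Product: 28 (3S,5R,6S,7S)-7-acetoxy-2-[(1S,4R)-3-(bromomethyl)-4-(tert-butyldimethylsilyloxy)cyclopent-2-en-1-yl]-3-(tert-butyldimethylsilyloxy)-6,10-dimethylundeca-1,9-diene-5-carbaldehyde
Conditions: PhI(OCOCF3)2, MeCN/H2O (9:1), 0 °C, 10 min; used at once
Reagents that add atoms: water, O
Why: Oxidative dethioacetalization with the hypervalent iodine reagent is fast at 0 °C and should leave the alkenes, the allylic bromide, the silyl ethers and the acetate intact.

Step 19
Reactants: 28 (3S,5R,6S,7S)-7-acetoxy-2-[(1S,4R)-3-(bromomethyl)-4-(tert-butyldimethylsilyloxy)cyclopent-2-en-1-yl]-3-(tert-butyldimethylsilyloxy)-6,10-dimethylundeca-1,9-diene-5-carbaldehyde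
Product: 30 (2S,3S)-2-[(2R,3aS,5S,7R,8S,8aR)-2,5-bis(tert-butyldimethylsilyloxy)-8-hydroxy-1,4-dimethylidenedecahydroazulen-7-yl]-6-methylhept-5-en-3-yl acetate, via allylchromium reagent 29 (not isolated)
Conditions: CrCl2 (8 equiv), THF, rt, syringe-pump addition of 28 (final 0.002 M); aq. work-up
Reagents that add atoms: chromium dichloride, Cl[Cr]Cl (into 29 only)
Why: Two single-electron transfers from CrCl2 turn the primary allylic C–Br bond into a σ-allylchromium reagent (trivalent chromium on the exocyclic CH2), which adds to the tethered aldehyde with allylic transposition through a six-membered Zimmerman–Traxler chair, so that ring carbon C8a bonds to C8 and the exocyclic C1=CH2 alkene is left behind; this is an intramolecular Nozaki–Hiyama–Kishi allylation, a reaction type with close precedent for medium carbocycles. The seven-membered ring closes in a 7-exo-trig mode at the aldehyde carbon. At C8a, the chromium-bearing chair should form on the cyclopentene face anti to the C2 silyloxy group and to the C3a–C4 bond, which gives the trans ring fusion. At C8, the ring holds C3a trans to CH2Cr across the C1=C8a bond (an E-type allyl unit), so with the aldehyde substituent C7 equatorial the chair gives the anti 8S,8aR pair, and Felkin–Anh control by C7 (branched side chain anti to the incoming carbon, ring CH2 inside) selects the same aldehyde face, so the three elements are matched. The step needs chemoselectivity among three alkenes and two carbonyl groups and γ- over α-attack: only the allylic bromide is activated, organochromium reagents ignore the acetate and need no Lewis acid (which would trigger ene cyclization of the aldehyde onto the prenyl or C4-methylene alkenes), α-attack would require a nine-membered ring, and high dilution suppresses intermolecular coupling.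

Step 20
Reactants: 30 (2S,3S)-2-[(2R,3aS,5S,7R,8S,8aR)-2,5-bis(tert-butyldimethylsilyloxy)-8-hydroxy-1,4-dimethylidenedecahydroazulen-7-yl]-6-methylhept-5-en-3-yl acetate
Product: 31 (2S,3S)-6-methyl-2-[(2R,3aS,5S,7R,8S,8aR)-2,5,8-trihydroxy-1,4-dimethylidenedecahydroazulen-7-yl]hept-5-en-3-yl acetate
Conditions: HF·pyridine, THF, 0 °C → rt
Reagents that add atoms: none
Why: Cleavage of the two secondary silyl ethers by HF under weakly acidic conditions, which should neither hydrolyse nor move the acetate.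

**Compound list**

1 | 4-methylpent-3-en-1-ol | CC(C)=CCCO | starting material
2 | 4-methylpent-3-enal | CC(C)=CCC=O | intermediate
3 | (R)-4-benzyl-3-propanoyl-1,3-thiazolidine-2-thione | CCC(=O)N1[C@H](Cc2ccccc2)CSC1=S | starting material
4 | trichlorotitanium (Z)-enolate of 3 (not isolated) | C/C=C(\O[Ti](Cl)(Cl)Cl)N1[C@H](Cc2ccccc2)CSC1=S | intermediate
5 | (R)-4-benzyl-3-[(2R,3S)-3-hydroxy-2,6-dimethylhept-5-enoyl]-1,3-thiazolidine-2-thione | O=C([C@H](C)[C@@H](O)CC=C(C)C)N1[C@H](Cc2ccccc2)CSC1=S | intermediate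
6 | (R)-4-benzyl-3-[(2R,3S)-2,6-dimethyl-3-(triethylsilyloxy)hept-5-enoyl]-1,3-thiazolidine-2-thione | O=C([C@H](C)[C@@H](O[Si](CC)(CC)CC)CC=C(C)C)N1[C@H](Cc2ccccc2)CSC1=S | intermediate
7 | (2R,3S)-2,6-dimethyl-3-(triethylsilyloxy)hept-5-enal | O=C[C@H](C)[C@@H](O[Si](CC)(CC)CC)CC=C(C)C | intermediate
8 | methyl (2Z,4S,5S)-4,8-dimethyl-5-(triethylsilyloxy)nona-2,7-dienoate (not isolated) | COC(=O)/C=C\[C@H](C)[C@@H](O[Si](CC)(CC)CC)CC=C(C)C | intermediate
9 | (5S,6S)-5-methyl-6-(3-methylbut-2-en-1-yl)-5,6-dihydro-2H-pyran-2-one | O=C1C=C[C@H](C)[C@H](CC=C(C)C)O1 | intermediate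
10 | (4R,5S,6S)-4-(1,3-dithian-2-yl)-5-methyl-6-(3-methylbut-2-en-1-yl)oxan-2-one | O=C1C[C@@H](C2SCCCS2)[C@H](C)[C@H](CC=C(C)C)O1 | intermediate
11 | (S)-4-(tert-butyldimethylsilyloxy)cyclopent-2-en-1-one | O=C1C=C[C@@H](O[Si](C)(C)C(C)(C)C)C1 | starting material
12 | (3R,4S)-4-(tert-butyldimethylsilyloxy)-3-[(trimethylsilyl)ethynyl]cyclopentan-1-one (not isolated) | O=C1C[C@H](C#C[Si](C)(C)C)[C@@H](O[Si](C)(C)C(C)(C)C)C1 | intermediate
13 | (S)-4-[(trimethylsilyl)ethynyl]cyclopent-2-en-1-one | O=C1C=C[C@@H](C#C[Si](C)(C)C)C1 | intermediate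
14 | (S)-2-(hydroxymethyl)-4-[(trimethylsilyl)ethynyl]cyclopent-2-en-1-one | O=C1C(CO)=C[C@@H](C#C[Si](C)(C)C)C1 | intermediate
15 | (1R,4S)-2-(hydroxymethyl)-4-[(trimethylsilyl)ethynyl]cyclopent-2-en-1-ol (not isolated) | OCC1=C[C@@H](C#C[Si](C)(C)C)C[C@H]1O | intermediate
16 | (1R,4S)-4-ethynyl-2-(hydroxymethyl)cyclopent-2-en-1-ol | OCC1=C[C@@H](C#C)C[C@H]1O | intermediate
17 | (1R,4S)-1-(tert-butyldimethylsilyloxy)-2-[(tert-butyldimethylsilyloxy)methyl]-4-ethynylcyclopent-2-ene | CC(C)(C)[Si](C)(C)OCC1=C[C@@H](C#C)C[C@H]1O[Si](C)(C)C(C)(C)C | intermediate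
18 | diisobutyl{1-[(1S,4R)-4-(tert-butyldimethylsilyloxy)-3-[(tert-butyldimethylsilyloxy)methyl]cyclopent-2-en-1-yl]ethenyl}aluminium (not isolated) | CC(C)(C)[Si](C)(C)OCC1=C[C@@H](C(=C)[Al](CC(C)C)CC(C)C)C[C@H]1O[Si](C)(C)C(C)(C)C | intermediate
19 | (1R,4S)-1-(tert-butyldimethylsilyloxy)-2-[(tert-butyldimethylsilyloxy)methyl]-4-(1-iodoethenyl)cyclopent-2-ene | CC(C)(C)[Si](C)(C)OCC1=C[C@@H](C(=C)I)C[C@H]1O[Si](C)(C)C(C)(C)C | intermediate
20 | {1-[(1S,4R)-4-(tert-butyldimethylsilyloxy)-3-[(tert-butyldimethylsilyloxy)methyl]cyclopent-2-en-1-yl]ethenyl}lithium (not isolated) | CC(C)(C)[Si](C)(C)OCC1=C[C@@H](C(=C)[Li])C[C@H]1O[Si](C)(C)C(C)(C)C | intermediate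
21 | (5R,6S,7S)-2-[(1S,4R)-4-(tert-butyldimethylsilyloxy)-3-[(tert-butyldimethylsilyloxy)methyl]cyclopent-2-en-1-yl]-5-(1,3-dithian-2-yl)-7-hydroxy-6,10-dimethylundeca-1,9-dien-3-one | CC(C)(C)[Si](C)(C)OCC1=C[C@@H](C(=C)C(=O)C[C@@H](C2SCCCS2)[C@H](C)[C@@H](O)CC=C(C)C)C[C@H]1O[Si](C)(C)C(C)(C)C | intermediate
22 | (5R,6S,7S)-7-acetoxy-2-[(1S,4R)-4-(tert-butyldimethylsilyloxy)-3-[(tert-butyldimethylsilyloxy)methyl]cyclopent-2-en-1-yl]-5-(1,3-dithian-2-yl)-6,10-dimethylundeca-1,9-dien-3-one | CC(C)(C)[Si](C)(C)OCC1=C[C@@H](C(=C)C(=O)C[C@@H](C2SCCCS2)[C@H](C)[C@@H](OC(C)=O)CC=C(C)C)C[C@H]1O[Si](C)(C)C(C)(C)C | intermediate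
23 | (3S,5R,6S,7S)-7-acetoxy-2-[(1S,4R)-4-(tert-butyldimethylsilyloxy)-3-[(tert-butyldimethylsilyloxy)methyl]cyclopent-2-en-1-yl]-5-(1,3-dithian-2-yl)-6,10-dimethylundeca-1,9-dien-3-ol | CC(C)(C)[Si](C)(C)OCC1=C[C@@H](C(=C)[C@@H](O)C[C@@H](C2SCCCS2)[C@H](C)[C@@H](OC(C)=O)CC=C(C)C)C[C@H]1O[Si](C)(C)C(C)(C)C | intermediate
24 | (3S,5R,6S,7S)-7-acetoxy-3-(tert-butyldimethylsilyloxy)-2-[(1S,4R)-4-(tert-butyldimethylsilyloxy)-3-[(tert-butyldimethylsilyloxy)methyl]cyclopent-2-en-1-yl]-5-(1,3-dithian-2-yl)-6,10-dimethylundeca-1,9-diene | CC(C)(C)[Si](C)(C)OCC1=C[C@@H](C(=C)[C@@H](O[Si](C)(C)C(C)(C)C)C[C@@H](C2SCCCS2)[C@H](C)[C@@H](OC(C)=O)CC=C(C)C)C[C@H]1O[Si](C)(C)C(C)(C)C | intermediate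
25 | (3S,5R,6S,7S)-7-acetoxy-3-(tert-butyldimethylsilyloxy)-2-[(1S,4R)-4-(tert-butyldimethylsilyloxy)-3-(hydroxymethyl)cyclopent-2-en-1-yl]-5-(1,3-dithian-2-yl)-6,10-dimethylundeca-1,9-diene | OCC1=C[C@@H](C(=C)[C@@H](O[Si](C)(C)C(C)(C)C)C[C@@H](C2SCCCS2)[C@H](C)[C@@H](OC(C)=O)CC=C(C)C)C[C@H]1O[Si](C)(C)C(C)(C)C | intermediate
26 | methanesulfonate of 25 at the primary allylic oxygen (not isolated) | CS(=O)(=O)OCC1=C[C@@H](C(=C)[C@@H](O[Si](C)(C)C(C)(C)C)C[C@@H](C2SCCCS2)[C@H](C)[C@@H](OC(C)=O)CC=C(C)C)C[C@H]1O[Si](C)(C)C(C)(C)C | intermediate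
27 | (3S,5R,6S,7S)-7-acetoxy-2-[(1S,4R)-3-(bromomethyl)-4-(tert-butyldimethylsilyloxy)cyclopent-2-en-1-yl]-3-(tert-butyldimethylsilyloxy)-5-(1,3-dithian-2-yl)-6,10-dimethylundeca-1,9-diene | BrCC1=C[C@@H](C(=C)[C@@H](O[Si](C)(C)C(C)(C)C)C[C@@H](C2SCCCS2)[C@H](C)[C@@H](OC(C)=O)CC=C(C)C)C[C@H]1O[Si](C)(C)C(C)(C)C | intermediate
28 | (3S,5R,6S,7S)-7-acetoxy-2-[(1S,4R)-3-(bromomethyl)-4-(tert-butyldimethylsilyloxy)cyclopent-2-en-1-yl]-3-(tert-butyldimethylsilyloxy)-6,10-dimethylundeca-1,9-diene-5-carbaldehyde | BrCC1=C[C@@H](C(=C)[C@@H](O[Si](C)(C)C(C)(C)C)C[C@@H](C=O)[C@H](C)[C@@H](OC(C)=O)CC=C(C)C)C[C@H]1O[Si](C)(C)C(C)(C)C | intermediate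
29 | dichlorochromium σ-allyl reagent from 28 (CH2Br replaced by CH2CrCl2, trivalent chromium; not isolated) | Cl[Cr](Cl)CC1=C[C@@H](C(=C)[C@@H](O[Si](C)(C)C(C)(C)C)C[C@@H](C=O)[C@H](C)[C@@H](OC(C)=O)CC=C(C)C)C[C@H]1O[Si](C)(C)C(C)(C)C | intermediate
30 | (2S,3S)-2-[(2R,3aS,5S,7R,8S,8aR)-2,5-bis(tert-butyldimethylsilyloxy)-8-hydroxy-1,4-dimethylidenedecahydroazulen-7-yl]-6-methylhept-5-en-3-yl acetate | C=C1[C@@H]2[C@@H](O)[C@@H]([C@H](C)[C@H](CC=C(C)C)OC(C)=O)C[C@H](O[Si](C)(C)C(C)(C)C)C(=C)[C@H]2C[C@H]1O[Si](C)(C)C(C)(C)C | intermediate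
31 | (2S,3S)-6-methyl-2-[(2R,3aS,5S,7R,8S,8aR)-2,5,8-trihydroxy-1,4-dimethylidenedecahydroazulen-7-yl]hept-5-en-3-yl acetate | C=C1[C@@H]2[C@@H](O)[C@@H]([C@H](C)[C@H](CC=C(C)C)OC(C)=O)C[C@H](O)C(=C)[C@H]2C[C@H]1O | target

**Step count and risks**

Total step count: 20. Longest linear sequence: 15 (steps 1–6, then 12–20).

Steps most likely to fail:

Step 19. The ring closure may suffer from poor facial selectivity at C8a/C8, or intermolecular coupling may outrun cyclization. The fallback changes the organochromium addition into a promoter-free allylboration and sets out from bromide 27. Pd2(dba)3-catalysed borylation with B2pin2 in DMSO should give the primary allylboronate, the pinacol (cyclopentenylmethyl)boronate of 27 F1. Alkylative dithiane hydrolysis (MeI, CaCO3, aqueous MeCN) would release the aldehyde allylboronate F2, which is expected to cyclize on standing through the same closed chair, tightened by the short B–O and B–C bonds, to the O-boronate of the ring-closed product F3. Mild aqueous work-up returns to the route at 30.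

Step 7. The DBU-mediated elimination may erode the stereocentre by γ-deprotonation of the alkynyl enone, or move the ring alkene into conjugation with the alkyne. The fallback sets out from 11 and replaces silanolate expulsion by elimination of a better leaving group under weak base. The conjugate adduct 12 would be isolated and its silyl ether cleaved with aqueous HF in MeCN to (3R,4S)-4-hydroxy-3-[(trimethylsilyl)ethynyl]cyclopentan-1-one F4. MsCl and Et3N at −40 °C would convert this through (1S,2R)-4-oxo-2-[(trimethylsilyl)ethynyl]cyclopentyl methanesulfonate F5, which eliminates under these conditions and returns to the route at 13.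

Step 12. The hindered alkenyllithium may enolize the lactone instead of adding, or add twice once the hemiketal opens. The fallback changes the acyl acceptor from the lactone to an open-chain Weinreb amide and sets out from 10. MeNH(OMe)·HCl with AlMe3 should give (3R,4S,5S)-3-(1,3-dithian-2-yl)-5-hydroxy-N-methoxy-N,4,8-trimethylnon-7-enamide F6. Et3SiCl and imidazole would give its triethylsilyl ether F7. Alkenyllithium 20 then adds once, through the stable chelate, to give the 7-O-triethylsilyl ether of 21 F8. PPTS in MeOH at 0 °C removes the triethylsilyl group and returns to the route at 21.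

**Further compounds**

F1 | step 19 | pinacol boronate of 27 (CH2Br replaced by CH2B(pin)) | CC1(C)OB(OC1(C)C)CC2=C[C@@H](C(=C)[C@@H](O[Si](C)(C)C(C)(C)C)C[C@@H](C3SCCCS3)[C@H](C)[C@@H](OC(C)=O)CC=C(C)C)C[C@H]2O[Si](C)(C)C(C)(C)C
F2 | step 19 | aldehyde allylboronate (dithiane of F1 replaced by CHO) | CC1(C)OB(OC1(C)C)CC2=C[C@@H](C(=C)[C@@H](O[Si](C)(C)C(C)(C)C)C[C@@H](C=O)[C@H](C)[C@@H](OC(C)=O)CC=C(C)C)C[C@H]2O[Si](C)(C)C(C)(C)C
F3 | step 19 | 8-O-(pinacolatoboryl) derivative of 30 | C=C1[C@@H]2[C@@H](OB3OC(C)(C)C(C)(C)O3)[C@@H]([C@H](C)[C@H](CC=C(C)C)OC(C)=O)C[C@H](O[Si](C)(C)C(C)(C)C)C(=C)[C@H]2C[C@H]1O[Si](C)(C)C(C)(C)C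
F4 | step 7 | (3R,4S)-4-hydroxy-3-[(trimethylsilyl)ethynyl]cyclopentan-1-one | O=C1C[C@H](C#C[Si](C)(C)C)[C@@H](O)C1
F5 | step 7 | (1S,2R)-4-oxo-2-[(trimethylsilyl)ethynyl]cyclopentyl methanesulfonate | O=C1C[C@H](C#C[Si](C)(C)C)[C@@H](OS(C)(=O)=O)C1
F6 | step 12 | (3R,4S,5S)-3-(1,3-dithian-2-yl)-5-hydroxy-N-methoxy-N,4,8-trimethylnon-7-enamide | CON(C)C(=O)C[C@@H](C1SCCCS1)[C@H](C)[C@@H](O)CC=C(C)C
F7 | step 12 | (3R,4S,5S)-3-(1,3-dithian-2-yl)-N-methoxy-N,4,8-trimethyl-5-(triethylsilyloxy)non-7-enamide | CON(C)C(=O)C[C@@H](C1SCCCS1)[C@H](C)[C@@H](O[Si](CC)(CC)CC)CC=C(C)C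
F8 | step 12 | 7-O-triethylsilyl ether of 21 | CC(C)(C)[Si](C)(C)OCC1=C[C@@H](C(=C)C(=O)C[C@@H](C2SCCCS2)[C@H](C)[C@@H](O[Si](CC)(CC)CC)CC=C(C)C)C[C@H]1O[Si](C)(C)C(C)(C)C
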